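The ratio of two logarithms opens this flask: with ln(charged/left) for each substrate, the left-handed value over the right-handed one in the cedar run at 25.0 min reads 1.79, the selectivity factor.

in all of them: gas 200 mM (held)
- ash: left-handed substrate 0.50 M; right-handed substrate 0.50 M; catalyst 17 mM; run made earlier
- maple: left-handed substrate 0.50 M; right-handed substrate 0.50 M; catalyst 26 mM; run made earlier
- cedar: left-handed substrate 0.25 M; right-handed substrate 0.25 M; catalyst 12 mM; run made earlier
- flask: left-handed substrate 0.50 M; right-handed substrate 0.50 M; catalyst 12 mM; time 25 min

| run | time / min | left-handed substrate / % | right-handed substrate / % |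
|---|---|---|---|
| ash | 4.00 | 40.2 | 44.3 |
| ash | 8.00 | 32.7 | 38.9 |
| ash | 10.0 | 29.7 | 36.6 |
| ash | 15.0 | 22.1 | 31.7 |
| ash | 20.0 | 17.8 | 26.3 |
| ash | 25.0 | 13.1 | 22.3 |
| maple | 1.33 | 45.8 | 48.0 |
| maple | 4.00 | 37.7 | 42.5 |
| maple | 8.00 | 25.9 | 35.2 |
| maple | 10.0 | 23.6 | 32.9 |
| maple | 15.0 | 14.8 | 25.2 |
| maple | 20.0 | 10.4 | 20.1 |
| maple | 25.0 | 7.1 | 16.1 |
| cedar | 2.00 | 46.9 | 48.3 |
| cedar | 4.00 | 42.5 | 45.3 |
| cedar | 8.00 | 36.1 | 42.0 |
| cedar | 12.0 | 30.6 | 38.2 |
| cedar | 25.0 | 19.1 | 29.2 |

(each reading ± 0.5 percentage points)

- catalyst is single-handed; left-handed substrate and right-handed substrate are mirror images of each other, charged as a racemate, each of them at the stated concentration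
- at the start none of the gas is in solution
- an excess is below zero if the other one leads

* part of the left-handed substrate and right-handed substrate charged together that has reacted at 25 min
* excess of left-handed product over right-handed product in the product at 25 min
* excess of right-handed substrate over left-handed substrate among what is left of the two at 25 min

I call ln(charged/left) divided by the charged c(catalyst), at 25 min, the fall per catalyst. For the left-handed substrate it reads 0.0802 /mM in cedar, 0.0788 /mM in ash and 0.0751 /mM in maple, though cedar holds half the substrate of ash. So in the flask, at 12 mM of catalyst, I expect 38.2% of the left-handed charge and 58.4% of the right-handed charge to remain: c 51.7%, eP 19.5%, eS 20.9%.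

The forecast says 51.7%, 19.1% and 20.5%, holding that “halving the substrate leaves the rate constant unchanged”; its c matches mine, and its two excesses lie slightly lower than mine.

The flask gives 52.1%, 18.7% and 20.3%.

    gas ⇌ reagent, rate k1*(csat - [reagent]) (kL = 0.0370 /s)
    reagent + catalyst + right-handed substrate → catalyst + right-handed product (k = 0.800 /M²/s)
    catalyst ⇌ dormant form (K = 2.40, k = 0.150 /s)
    2 reagent → self-condensation product (k = 0.0640 /M/s)
    reagent + catalyst + left-handed substrate → catalyst + left-handed product (k = 1.40 /M²/s)

In the flask, 38% of the left-handed charge remains at 25.0 min, a fall per catalyst of 0.0806 /mM, and c(reagent) moves from 0.129 M to 0.133 M between 2.50 min and 25.0 min, while the catalyst stands at 29.4% of its charge at the first of these times and 29.4% at the second, with 70.6% as dormant form at the second: between these times the flask is pseudo-first-order in each substrate. The neighbour flask, changed from the flask by its 0.020 M of catalyst, also shows 0.133 M of reagent at 25.0 min. There the fall per catalyst predicts 20.1% of the left-handed charge and 40.8% of the right-handed charge remaining, so c 69.5%. That neighbour flask gives 21% of the left-handed charge remaining and c 69.5%.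

The runs were computed with made-up constants, noise included.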